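The easy step is to look at how the target climbs in the earlier runs.

| flask | solid substrate | first nucleophile | second nucleophile | temperature | remark | time |
|---|---|---|---|---|---|---|
| gamma | 35 mM | 31.5 mM | 46 mM | 71 °C | run made earlier |  |
| theta | 35 mM | 31.5 mM | 73 mM | 85 °C | run made earlier |  |
| epsilon | 35 mM | 16 mM | 33.2 mM | 71 °C | run made earlier |  |
| dusk | 35 mM | 31.5 mM | 33.2 mM |  | at 90 °C until 6.0 min, from then on at 65 °C | 30 min |
| dawn | 35 mM | 31.5 mM | 33.2 mM | 65 °C |  | 30 min |
| midnight | 35 mM | 31.5 mM | 33.2 mM | 90 °C |  | 30 min |

| run | time / min | target / % |
|---|---|---|
| gamma | 5.00 | 0 |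
| gamma | 10.0 | 7 |
| gamma | 15.0 | 14 |
| gamma | 20.0 | 14 |
| gamma | 25.0 | 17 |
| gamma | 30.0 | 25 |
| gamma | 40.0 | 30 |
| theta | 0.667 | 1 |
| theta | 2.00 | 2 |
| theta | 4.00 | 0 |
| theta | 6.00 | 3 |
| theta | 8.00 | 3 |
| theta | 12.0 | 6 |
| theta | 15.0 | 6 |
| epsilon | 8.00 | 1 |
| epsilon | 15.0 | 9 |
| epsilon | 20.0 | 8 |
| epsilon | 30.0 | 18 |
| epsilon | 40.0 | 26 |

(readings scatter by 2 percentage points)

- solid, in amounts per volume of the solution: solid substrate
- at the start none of the solid substrate is in solution
- what has only dissolved of solid substrate counts as not reacted

- the best flask by amount of target, in percent of the solid substrate charged; "all alike" if 1.5 percentage points covers them all (dusk / dawn / midnight / all alike)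
- amount of target at the end, in percent of the solid substrate charged, dusk
- amount of target at the end, in percent of the solid substrate charged, dawn
- amount of target at the end, in percent of the solid substrate charged, midnight

In gamma the target rises roughly straight, to 30% at 40.0 min, so I read a steady feed from the solid substrate. But each reading scatters by 2 percentage points. Epsilon has half the first nucleophile of gamma, and less second nucleophile, yet it reaches 26% at 40.0 min. So I suppose that the two nucleophiles compete for one feed. I give them equal weight, a selectivity factor of 1. The first nucleophile's share of the two charges is then 0.406 in gamma and 0.325 in epsilon.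

Now I define the pass time, the time the whole charge of solid substrate would need to pass through at that steady feed: time times share, over target fraction. Gamma gives 54.2 min. Epsilon gives 50.0 min, at the same temperature. Theta, hotter, gives 75.4 min, but from a reading of 6% at 15.0 min, with its scatter of 2 points, so I have no temperature rule. Dusk, dawn and midnight carry the same charges, so their share is 0.487. With gamma's pass time and no temperature rule, I reckon 27.0% of target at 30 min in each, and I call them alike.

The forecast differs: it picks dusk, with 18% in dusk, 13% in dawn and 14% in midnight, judging “Midnight is fast but unselective”.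

Midnight is best at 40.0%, above dusk at 25.5% and dawn at 22.7%.

    first nucleophile + intermediate → target (k = 210 /M/s, Ea = 49.0 kJ/mol)
    second nucleophile + intermediate → other capture product (k = 330 /M/s, Ea = 39.0 kJ/mol)
    starting material → intermediate (k = 0.0410 /s, Ea = 88.0 kJ/mol)
    solid substrate ⇌ starting material, rate k4*(cs4 - [starting material]) while solid is left; crystals form when [starting material] > cs4 (solubility = 8.80 mM, k = 0.00230 /s)
    starting material + intermediate → side product (k = 0.290 /M/s, Ea = 65.0 kJ/mol)
    (constants at 90 °C)

Reckoned with the share from the charges, the pass time is 64.4 min in dawn and 36.5 min in midnight, on either side of the 54.2 min from gamma. The neighbour is dawn with 13 mM of second nucleophile. Its share from the charges is 0.708, so dawn's pass time gives 33.0% of target. The neighbour holds 39.2% of target and 25.4% of other capture product at 30 min.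

The earlier runs and the new flask were computed with constants of no real substance, and the scatter is random.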